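The middle flavan unit is not brought in as a flavan. Its pyran ring C (O1–C2–C3–C4–C4a–C8a) is disconnected as the formal [4+2] adduct (oxa-Povarov) of an O-aryl oxocarbenium ion, C4a=C8a–O1(+)=C2, raised on a phloroglucinol ring A that already carries the top epiafzelechin at C8, and an (E)-enol acetate, C3=C4, mounted on C8 of the bottom epiafzelechin. One operation joins both halves, forms C2–C3 and C4–C4a and creates the three stereocentres of the middle unit. It exploits the free C4a–H ortho to O1 of the phloroglucinol ring and the cation-stabilising 2,4,6-trioxygenated ring A of the bottom unit at C4.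

Key step: step 12

Remark: (−)-epiafzelechin (2R,3R) is taken as a purchasable natural flavan-3-ol; flavan numbering is used for every unit, and top, middle and bottom name the three units of the target joined 4β→8.

Step 1
Reactants: 1 (−)-epiafzelechin
Product: 2 5,7,4′-tri-O-benzyl-(−)-epiafzelechin
Conditions: BnBr, K2CO3, DMF, 0 °C to rt, argon
Reagents that add atoms: benzyl bromide BrCc1ccccc1
Why: Williamson etherification under carbonate alkylates the three phenols and leaves the secondary 3-OH, and no stereocentre is touched.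

Step 2
Reactants: 2 5,7,4′-tri-O-benzyl-(−)-epiafzelechin
Product: 3 3,5,7,4′-tetra-O-benzyl-(−)-epiafzelechin
Conditions: NaH, BnBr, DMF, 0 °C to rt
Reagents that add atoms: benzyl bromide BrCc1ccccc1
Why: Williamson benzylation of the remaining secondary alkoxide is safe once no free phenol is left that could open ring C.

Step 3
Reactants: 3 3,5,7,4′-tetra-O-benzyl-(−)-epiafzelechin
Product: 4 3,5,7,4′-tetra-O-benzyl-4β-(2-ethoxyethoxy)epiafzelechin
Conditions: DDQ, 2-ethoxyethanol, CH2Cl2, rt
Reagents that add atoms: 2-ethoxyethanol CCOCCO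
Why: Benzylic oxidation by DDQ hydride abstraction at C4 gives a cation stabilised by O1 and the 5- and 7-oxygens of ring A, which the alcohol captures trans to the 3-benzyloxy group; this centre is ionised again in step 4.

Step 4
Reactants: 4 3,5,7,4′-tetra-O-benzyl-4β-(2-ethoxyethoxy)epiafzelechin; 5 3,5-bis(benzyloxy)phenol
Product: 6 4β-[2-hydroxy-4,6-bis(benzyloxy)phenyl]-3,5,7,4′-tetra-O-benzylepiafzelechin
Conditions: 5 (4 equiv), TMSOTf (cat.), 4 Å MS, CH2Cl2, −78 °C
Reagents that add atoms: none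
Why: Friedel–Crafts alkylation through the C4 cation should occur at one of the two equivalent ring carbons ortho to the free OH (the least hindered sites) and from the face trans to the axial 3-benzyloxy group, which sets the 4β (3,4-trans) bond as is usual for 2,3-cis flavans.

Step 5
Reactants: 7 4-(benzyloxy)benzyl chloride
Product: 8 4-(benzyloxy)benzyl phenyl sulfide
Conditions: PhSH, K2CO3, acetone, rt
Reagents that add atoms: thiophenol Sc1ccccc1
Why: SN2 thioetherification of a benzylic chloride by thiophenolate.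

Step 6
Reactants: 8 4-(benzyloxy)benzyl phenyl sulfide
Product: 9 [4-(benzyloxy)phenyl](chloro)methyl phenyl sulfide (racemic, used crude)
Conditions: NCS, CH2Cl2, 0 °C to rt; filter off succinimide
Reagents that add atoms: N-chlorosuccinimide ClN1C(=O)CCC1=O
Why: α-Chlorination of a sulfide runs through the chlorosulfonium and thionium ions (Pummerer-type) and should select the benzylic carbon.

Step 7
Reactants: 6 4β-[2-hydroxy-4,6-bis(benzyloxy)phenyl]-3,5,7,4′-tetra-O-benzylepiafzelechin; 9 [4-(benzyloxy)phenyl](chloro)methyl phenyl sulfide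
Product: 10 4β-{2-[[4-(benzyloxy)phenyl](phenylthio)methoxy]-4,6-bis(benzyloxy)phenyl}-3,5,7,4′-tetra-O-benzylepiafzelechin (both epimers at the acetal carbon)
Conditions: Cs2CO3, DMF, 0 °C to rt; Et3N-deactivated silica
Reagents that add atoms: none
Why: O-Alkylation of the caesium phenoxide by the α-chloro sulfide (SN1-like through the thionium ion) should give the mixed O,S-acetal; its epimeric acetal carbon is of no consequence because it becomes planar in step 12.

Step 8
Reactants: 3 3,5,7,4′-tetra-O-benzyl-(−)-epiafzelechin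
Product: 11 8-bromo-3,5,7,4′-tetra-O-benzylepiafzelechin
Conditions: NBS, CH2Cl2, −40 °C to rt
Reagents that add atoms: N-bromosuccinimide BrN1C(=O)CCC1=O
Why: Electrophilic aromatic bromination goes to C8, the most nucleophilic position of the 5,7-dialkoxy ring A.

Step 9
Reactants: 11 8-bromo-3,5,7,4′-tetra-O-benzylepiafzelechin; 12 (E)-1,2-bis(4,4,5,5-tetramethyl-1,3,2-dioxaborolan-2-yl)ethene
Product: 13 8-[(E)-2-(4,4,5,5-tetramethyl-1,3,2-dioxaborolan-2-yl)vinyl]-3,5,7,4′-tetra-O-benzylepiafzelechin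
Conditions: 12 (3 equiv), Pd(OAc)2 (cat.), SPhos, K3PO4, THF/H2O, 60 °C
Reagents that add atoms: none
Why: Suzuki–Miyaura coupling with an excess of the symmetrical bis-boronate should transfer one (E)-2-borylvinyl group with retention of alkene geometry.

Step 10
Reactants: 13 8-[(E)-2-(4,4,5,5-tetramethyl-1,3,2-dioxaborolan-2-yl)vinyl]-3,5,7,4′-tetra-O-benzylepiafzelechin
Product: 14 potassium (E)-2-(3,5,7,4′-tetra-O-benzylepiafzelechin-8-yl)vinyltrifluoroborate
Conditions: KHF2, MeOH/H2O, rt
Reagents that add atoms: potassium hydrogen difluoride F.[F-].[K+]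
Why: Exchange of the pinacol boronate for the trifluoroborate with KHF2 leaves the alkene geometry unchanged.

Step 11
Reactants: 14 potassium (E)-2-(3,5,7,4′-tetra-O-benzylepiafzelechin-8-yl)vinyltrifluoroborate
Product: 15 8-[(E)-2-acetoxyvinyl]-3,5,7,4′-tetra-O-benzylepiafzelechin
Conditions: AcOH, CuBr (cat.), DMAP (cat.), 4 Å MS, O2 (1 atm), MeCN, 40 °C
Reagents that add atoms: acetic acid CC(O)=O
Why: Copper-catalysed oxidative C–O coupling of an alkenyl trifluoroborate with a carboxylic acid (Chan–Lam type) proceeds with retention and should give the (E)-enol acetate.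

Step 12
Reactants: 10 4β-{2-[[4-(benzyloxy)phenyl](phenylthio)methoxy]-4,6-bis(benzyloxy)phenyl}-3,5,7,4′-tetra-O-benzylepiafzelechin; 15 8-[(E)-2-acetoxyvinyl]-3,5,7,4′-tetra-O-benzylepiafzelechin
Product: 17 undeca-O-benzyl epiafzelechin-(4β→8)-epiafzelechin-(4β→8)-epiafzelechin bearing a 3-O-acetyl group on the middle unit, via oxocarbenium ion 16 (not isolated)
Conditions: AgOTf (1.5 equiv), 2,6-di-tert-butyl-4-methylpyridine (2 equiv), 15 (1.5 equiv), 4 Å MS, CH2Cl2, −78 to −20 °C, dark
Reagents that add atoms: none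
Why: AgOTf removes the phenylthio group of 10 and leaves the (E)-O-aryl oxocarbenium ion 16, a 2-oxonia-diene C4a=C8a–O1(+)=C2; the enol acetate attacks C2 with its acetoxy-bearing carbon C3 because the charge that develops at C4 is benzylic to the 2,4,6-trioxygenated ring A of the bottom unit, and that cation (free or held as the cyclic acetoxonium ion) alkylates C4a, the only open position ortho to O1, with loss of a proton to the hindered base. The closest known reaction is the oxa-Povarov reaction, the cationic formal [4+2] cycloaddition of aryl oxocarbenium ions with styrenes to 2,4-disubstituted chromans. Ring C closes as a six-membered ring: a [4+2] closure in the concerted limit, a 6-exo-trig Friedel–Crafts alkylation at the benzylic cation in the stepwise limit. C3 and C4 should come out trans from the (E)-alkene geometry (suprafacial addition), backed by opening of the trans-acetoxonium ion with inversion, and C2 and C3 should come out cis from an approach with the acetoxy group endo and the bulky twisted aryl group exo to the (E)-oxocarbenium ion, whose 2-aryl group lies outside. The step needs attack of the alkene ahead of the ring A carbons, which the unhindered styrenic CH (against aryl CH groups flanked by two ether oxygens) and the excess of 15 should secure, and attack on the α face of the oxa-diene, for which the substrate offers only the top unit at C8 next to O1; this facial choice is the least secure point, and the other face would give a diastereomer that should be separable.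

Step 13
Reactants: 17 undeca-O-benzyl epiafzelechin-(4β→8)-epiafzelechin-(4β→8)-epiafzelechin bearing a 3-O-acetyl group on the middle unit
Product: 18 undeca-O-benzyl epiafzelechin-(4β→8)-epiafzelechin-(4β→8)-epiafzelechin with free 3-OH on the middle unit
Conditions: NaOMe (cat.), MeOH/THF, 40 °C
Reagents that add atoms: none
Why: Base-catalysed transesterification (Zemplén type) removes the only ester, while benzyl ethers and the acid-labile interflavan bonds are stable to base.

Step 14
Reactants: 18 undeca-O-benzyl epiafzelechin-(4β→8)-epiafzelechin-(4β→8)-epiafzelechin with free 3-OH on the middle unit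
Product: 19 epiafzelechin-(4β→8)-epiafzelechin-(4β→8)-epiafzelechin (CNP0191553.1)
Conditions: H2 (1 atm), Pd(OH)2/C, THF/MeOH/H2O, rt
Reagents that add atoms: none
Why: Neutral hydrogenolysis cleaves all eleven benzyl ethers and should leave the cyclic C2–O1 ethers and the C4–aryl bonds of the three flavan units intact.

Compound list
1 | (−)-epiafzelechin, (2R,3R)-2-(4-hydroxyphenyl)chromane-3,5,7-triol | O[C@@H]1Cc2c(O)cc(O)cc2O[C@@H]1c1ccc(O)cc1 | starting material
2 | 5,7,4′-tri-O-benzyl-(−)-epiafzelechin (3-OH free) | O[C@@H]1Cc2c(OCc3ccccc3)cc(OCc3ccccc3)cc2O[C@@H]1c1ccc(OCc2ccccc2)cc1 | intermediate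
3 | 3,5,7,4′-tetra-O-benzyl-(−)-epiafzelechin | c1ccccc1CO[C@@H]1Cc2c(OCc3ccccc3)cc(OCc3ccccc3)cc2O[C@@H]1c1ccc(OCc2ccccc2)cc1 | intermediate
4 | 3,5,7,4′-tetra-O-benzyl-4β-(2-ethoxyethoxy)epiafzelechin (2,3-cis, 3,4-trans) | CCOCCO[C@H]1c2c(OCc3ccccc3)cc(OCc3ccccc3)cc2O[C@H](c2ccc(OCc3ccccc3)cc2)[C@@H]1OCc1ccccc1 | intermediate
5 | 3,5-bis(benzyloxy)phenol | Oc1cc(OCc2ccccc2)cc(OCc2ccccc2)c1 | starting material
6 | 4β-[2-hydroxy-4,6-bis(benzyloxy)phenyl]-3,5,7,4′-tetra-O-benzylepiafzelechin | Oc1cc(OCc2ccccc2)cc(OCc2ccccc2)c1[C@H]1c2c(OCc3ccccc3)cc(OCc3ccccc3)cc2O[C@H](c2ccc(OCc3ccccc3)cc2)[C@@H]1OCc1ccccc1 | intermediate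
7 | 4-(benzyloxy)benzyl chloride | ClCc1ccc(OCc2ccccc2)cc1 | starting material
8 | 4-(benzyloxy)benzyl phenyl sulfide | c1ccccc1SCc1ccc(OCc2ccccc2)cc1 | intermediate
9 | [4-(benzyloxy)phenyl](chloro)methyl phenyl sulfide (racemic) | ClC(Sc1ccccc1)c1ccc(OCc2ccccc2)cc1 | intermediate
10 | O,S-acetal: 4β-{2-[[4-(benzyloxy)phenyl](phenylthio)methoxy]-4,6-bis(benzyloxy)phenyl}-3,5,7,4′-tetra-O-benzylepiafzelechin (acetal carbon unassigned) | c1ccccc1COc1ccc(C(Sc2ccccc2)Oc2cc(OCc3ccccc3)cc(OCc3ccccc3)c2[C@H]2c3c(OCc4ccccc4)cc(OCc4ccccc4)cc3O[C@H](c3ccc(OCc4ccccc4)cc3)[C@@H]2OCc2ccccc2)cc1 | intermediate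
11 | 8-bromo-3,5,7,4′-tetra-O-benzylepiafzelechin | c1ccccc1CO[C@@H]1Cc2c(OCc3ccccc3)cc(OCc3ccccc3)c(Br)c2O[C@@H]1c1ccc(OCc2ccccc2)cc1 | intermediate
12 | (E)-1,2-bis(4,4,5,5-tetramethyl-1,3,2-dioxaborolan-2-yl)ethene | CC1(C)OB(/C=C/B2OC(C)(C)C(C)(C)O2)OC1(C)C | starting material
13 | 8-[(E)-2-(4,4,5,5-tetramethyl-1,3,2-dioxaborolan-2-yl)vinyl]-3,5,7,4′-tetra-O-benzylepiafzelechin | c1ccccc1CO[C@@H]1Cc2c(OCc3ccccc3)cc(OCc3ccccc3)c(/C=C/B3OC(C)(C)C(C)(C)O3)c2O[C@@H]1c1ccc(OCc2ccccc2)cc1 | intermediate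
14 | potassium (E)-2-(3,5,7,4′-tetra-O-benzylepiafzelechin-8-yl)vinyltrifluoroborate | [K+].c1ccccc1CO[C@@H]1Cc2c(OCc3ccccc3)cc(OCc3ccccc3)c(/C=C/[B-](F)(F)F)c2O[C@@H]1c1ccc(OCc2ccccc2)cc1 | intermediate
15 | 8-[(E)-2-acetoxyvinyl]-3,5,7,4′-tetra-O-benzylepiafzelechin | c1ccccc1CO[C@@H]1Cc2c(OCc3ccccc3)cc(OCc3ccccc3)c(/C=C/OC(C)=O)c2O[C@@H]1c1ccc(OCc2ccccc2)cc1 | intermediate
16 | (E)-O-aryl oxocarbenium ion from 10 (cation, triflate as counter-ion in the flask) | c1ccccc1COc1ccc(/C=[O+]/c2cc(OCc3ccccc3)cc(OCc3ccccc3)c2[C@H]2c3c(OCc4ccccc4)cc(OCc4ccccc4)cc3O[C@H](c3ccc(OCc4ccccc4)cc3)[C@@H]2OCc2ccccc2)cc1 | intermediate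
17 | undeca-O-benzyl trimer with 3-O-acetyl on the middle unit (benzyl on all phenols and on the 3-OH of top and bottom units) | c1ccccc1COc1ccc([C@H]2Oc3c(c(OCc4ccccc4)cc(OCc4ccccc4)c3[C@H]3c4c(OCc5ccccc5)cc(OCc5ccccc5)cc4O[C@H](c4ccc(OCc5ccccc5)cc4)[C@@H]3OCc3ccccc3)[C@H](c3c(OCc4ccccc4)cc(OCc4ccccc4)c4c3O[C@H](c3ccc(OCc5ccccc5)cc3)[C@H](OCc3ccccc3)C4)[C@H]2OC(C)=O)cc1 | intermediate
18 | undeca-O-benzyl trimer with free 3-OH on the middle unit | c1ccccc1COc1ccc([C@H]2Oc3c(c(OCc4ccccc4)cc(OCc4ccccc4)c3[C@H]3c4c(OCc5ccccc5)cc(OCc5ccccc5)cc4O[C@H](c4ccc(OCc5ccccc5)cc4)[C@@H]3OCc3ccccc3)[C@H](c3c(OCc4ccccc4)cc(OCc4ccccc4)c4c3O[C@H](c3ccc(OCc5ccccc5)cc3)[C@H](OCc3ccccc3)C4)[C@H]2O)cc1 | intermediate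
19 | epiafzelechin-(4β→8)-epiafzelechin-(4β→8)-epiafzelechin (CNP0191553.1) | Oc1ccc([C@H]2Oc3c(c(O)cc(O)c3[C@H]3c4c(O)cc(O)cc4O[C@H](c4ccc(O)cc4)[C@@H]3O)[C@H](c3c(O)cc(O)c4c3O[C@H](c3ccc(O)cc3)[C@H](O)C4)[C@H]2O)cc1 | target

Total step count: 14. Longest linear sequence: 9 steps (steps 1, 2, 8, 9, 10, 11, 12, 13, 14).

Steps most likely to fail

1. Step 12. The oxocarbenium ion may be consumed by arylation at ring A carbons (C8 or C6 of a flavan unit) instead of the alkene, and facial or endo/exo selectivity on the oxa-diene may be poor, so that the middle unit forms with the wrong sense relative to the top and bottom units. The fallback abandons the cycloaddition for two classical interflavan condensations. It sets out from 2, 3 and 4. Compound 2 is oxidised with DDQ in the presence of 2-ethoxyethanol to 5,7,4′-tri-O-benzyl-4β-(2-ethoxyethoxy)epiafzelechin F1, which keeps its 3-OH. TMSOTf-catalysed condensation of F1 with an excess of 3 at −78 °C should give the 4β→8 dimer, 5,7,4′-tri-O-benzylepiafzelechin-(4β→8)-3,5,7,4′-tetra-O-benzylepiafzelechin F2. A second TMSOTf-catalysed condensation of an excess of F2 with 4 should join the top unit to C8 of the upper unit of F2 and comes back to the route at 18, ready for step 14.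

2. Step 4. The cation may alkylate the carbon para to the free hydroxyl (between the two benzyloxy groups), alkylate oxygen, or alkylate the phenol twice. The fallback reverses the order of events so that no unsymmetrical phenol has to be alkylated at carbon. It sets out from 5, 9, 15 and 4. The caesium phenoxide of 5 is alkylated with 9 to the O,S-acetal 1,3-bis(benzyloxy)-5-{[4-(benzyloxy)phenyl](phenylthio)methoxy}benzene F3, whose two positions ortho to the acetal oxygen are equivalent. The silver-promoted [4+2] reaction of F3 with 15 (AgOTf, hindered pyridine base) should give the lower dimer, the middle-unit 3-O-acetate of hepta-O-benzyl epiafzelechin-(4β→8)-epiafzelechin F4. TMSOTf-catalysed condensation of an excess of F4 with 4 at −78 °C should then attach the top unit at C8 of the upper unit and comes back to the route at 17.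

3. Step 7. The hindered, ambident phenoxide may be alkylated at carbon by the soft thionium electrophile, and 9 may hydrolyse before it reacts. The fallback installs the C2 carbon one oxidation level lower and reaches the cation by hydride abstraction. It sets out from 6 and 7. Williamson etherification (K2CO3, DMF) should give the aryl benzyl ether 4β-{2-[4-(benzyloxy)benzyloxy]-4,6-bis(benzyloxy)phenyl}-3,5,7,4′-tetra-O-benzylepiafzelechin F5. Hydride abstraction from its 4-alkoxybenzylic CH2 with Ph3CBF4 in CH2Cl2 at low temperature, in the presence of 2,6-di-tert-butyl-4-methylpyridine, should give the same cation and comes back to the route at 16, which is intercepted by 15 as in step 12.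

Further compounds
F1 | step 12 | 5,7,4′-tri-O-benzyl-4β-(2-ethoxyethoxy)epiafzelechin (3-OH free) | CCOCCO[C@H]1c2c(OCc3ccccc3)cc(OCc3ccccc3)cc2O[C@H](c2ccc(OCc3ccccc3)cc2)[C@@H]1O
F2 | step 12 | 5,7,4′-tri-O-benzylepiafzelechin-(4β→8)-3,5,7,4′-tetra-O-benzylepiafzelechin (upper unit 3-OH free) | c1ccccc1COc1ccc([C@H]2Oc3cc(OCc4ccccc4)cc(OCc4ccccc4)c3[C@H](c3c(OCc4ccccc4)cc(OCc4ccccc4)c4c3O[C@H](c3ccc(OCc5ccccc5)cc3)[C@H](OCc3ccccc3)C4)[C@H]2O)cc1
F3 | step 4 | 1,3-bis(benzyloxy)-5-{[4-(benzyloxy)phenyl](phenylthio)methoxy}benzene | c1ccccc1COc1ccc(C(Sc2ccccc2)Oc2cc(OCc3ccccc3)cc(OCc3ccccc3)c2)cc1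
F4 | step 4 | 3-O-acetyl-5,7,4′-tri-O-benzylepiafzelechin-(4β→8)-3,5,7,4′-tetra-O-benzylepiafzelechin | c1ccccc1COc1ccc([C@H]2Oc3cc(OCc4ccccc4)cc(OCc4ccccc4)c3[C@H](c3c(OCc4ccccc4)cc(OCc4ccccc4)c4c3O[C@H](c3ccc(OCc5ccccc5)cc3)[C@H](OCc3ccccc3)C4)[C@H]2OC(C)=O)cc1
F5 | step 7 | 4β-{2-[4-(benzyloxy)benzyloxy]-4,6-bis(benzyloxy)phenyl}-3,5,7,4′-tetra-O-benzylepiafzelechin | c1ccccc1COc1ccc(COc2cc(OCc3ccccc3)cc(OCc3ccccc3)c2[C@H]2c3c(OCc4ccccc4)cc(OCc4ccccc4)cc3O[C@H](c3ccc(OCc4ccccc4)cc3)[C@@H]2OCc2ccccc2)cc1
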